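**Plan**

- Cuts: ring A (the cyclohexane; C1 ylidene carbon, C2 CH with the hydroxypropyl arm, C3 quaternary, C4 carbinol, C5 and C6 CH2) is opened at C1–C6. Further cuts are C4–CH3, C3–homofarnesyl, and the two bonds of a temporary cyclohexenone (ring B) that a Michael/aldol annulation makes.
- Enabling feature: in ring A, C4–C5–C6 is the C=O/α/β array of a ketone homoenolate, which can be stored as a 1-substituted cyclopropanol. C1 is the β-carbon of the enal, an sp2 carbon that can carry a triflate of fixed geometry.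
- Forward order: ring B from methyl acetoacetate and an enal; chain joined by alkylation; ring B cut between its ketone carbon and α-CH2 to release the CH2OH and hydroxypropyl arms; ester to cyclopropanol; acetal to E enol triflate; ring A closed; methyl added at C4; ester taken to the enal.
- Stereochemistry: C2 from the aminocatalysed Michael addition; C3 by alkylation trans to the C2 substituent on ring B; alkene geometry from E-selective triflation and stereoretentive coupling; C4 by equatorial methyl addition to the ring A ketone.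

Key step: step 15

Remark (assumption): centres that are destroyed later (C1 of 11, C3 of 14, C2/C3 of 15, the carbinol and α-carbons of 22 and 23) are carried as mixtures; descriptors are given only for centres that persist.

**Route**

Step 1
Reactants: 1 (2E,6E)-farnesol
Product: 2 (2E,6E)-farnesal
Conditions: MnO2 (activated, excess), CH2Cl2, rt
Reagents that add atoms: none
Why: MnO2 should oxidise only the allylic alcohol and leave the trisubstituted alkenes and their geometry untouched (allylic oxidation).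

Step 2
Reactants: 2 (2E,6E)-farnesal
Product: 3 (3E,7E)-4,8,12-trimethyltrideca-1,3,7,11-tetraene
Conditions: Ph3PCH3Br, KOtBu, THF, 0 °C to rt
Reagents that add atoms: methyltriphenylphosphonium bromide, C[P+](c1ccccc1)(c1ccccc1)c1ccccc1.[Br-]
Why: Wittig methylenation of the enal should give the terminal diene without touching the existing alkenes.

Step 3
Reactants: 3 (3E,7E)-4,8,12-trimethyltrideca-1,3,7,11-tetraene
Product: 5 (3E,7E)-4,8,12-trimethyltrideca-3,7,11-trien-1-ol (homofarnesol), via B-homofarnesyl-9-BBN 4 (not isolated)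
Conditions: 9-BBN (1.1 equiv), THF, 0 °C to rt; then aq. NaOH, H2O2, 0 °C
Reagents that add atoms: hydrogen peroxide, OO
Why: 9-BBN should add anti-Markovnikov to the only monosubstituted alkene, the trisubstituted alkenes being far slower (hydroboration–oxidation).

Step 4
Reactants: 5 homofarnesol
Product: 6 (3E,7E)-1-iodo-4,8,12-trimethyltrideca-3,7,11-triene (homofarnesyl iodide)
Conditions: PPh3, I2, imidazole, CH2Cl2, 0 °C
Reagents that add atoms: iodine, II
Why: Appel-type iodination converts the primary alcohol into the iodide under neutral conditions that spare the polyene.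

Step 5
Reactants: 7 methyl acetoacetate, 8 (E)-4,4-dimethoxybut-2-enal
Product: 11 methyl (6R)-6-(dimethoxymethyl)-2-oxocyclohex-3-ene-1-carboxylate, via Michael adduct 9 (not isolated), via aldol 10 (not isolated)
Conditions: (S)-2-{bis[3,5-bis(trifluoromethyl)phenyl](trimethylsilyloxy)methyl}pyrrolidine (10 mol%), PhCO2H (10 mol%), toluene, rt; then camphorsulfonic acid (10 mol%), 4 Å molecular sieves, 40 °C
Reagents that add atoms: none
Why: Iminium-activated Michael addition of the β-keto ester to the enal, then acid-promoted intramolecular aldol condensation (organocatalytic Robinson-type annulation); the (S)-catalyst shields one face of the iminium ion, so the acetal-bearing carbon (later ring A C2) should form with R configuration.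

Step 6
Reactants: 11 methyl (6R)-6-(dimethoxymethyl)-2-oxocyclohex-3-ene-1-carboxylate, 6 homofarnesyl iodide
Product: 12 methyl (1R,6R)-6-(dimethoxymethyl)-2-oxo-1-[(3E,7E)-4,8,12-trimethyltrideca-3,7,11-trien-1-yl]cyclohex-3-ene-1-carboxylate
Conditions: Cs2CO3, MeCN, rt
Reagents that add atoms: none
Why: C-alkylation of the doubly stabilised β-keto ester enolate with the primary iodide should occur anti to the pseudoaxial dimethoxymethyl group on the neighbouring carbon, which sets the quaternary centre (later ring A C3) with the chain trans to the acetal.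

Step 7
Reactants: 12 alkylated enone ester
Product: 14 methyl (1R,6R)-6-(dimethoxymethyl)-3-hydroxy-2-oxo-1-[(3E,7E)-4,8,12-trimethyltrideca-3,7,11-trien-1-yl]cyclohexane-1-carboxylate, via lithium enolate 13 (not isolated)
Conditions: LiBH(s-Bu)3 (1.1 equiv), THF, −78 °C; then 2-(phenylsulfonyl)-3-phenyloxaziridine, −78 to −20 °C; aq. NH4Cl
Reagents that add atoms: 2-(phenylsulfonyl)-3-phenyloxaziridine, O=S(=O)(N1OC1c1ccccc1)c1ccccc1
Why: The hindered borohydride should reduce the β-unsubstituted enone by 1,4-addition, and the regiodefined enolate is hydroxylated in the same flask by the N-sulfonyloxaziridine (conjugate reduction–enolate oxidation); the new carbinol centre is destroyed in step 8.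

Step 8
Reactants: 14 α-hydroxy ketone
Product: 17 methyl (2R,5E,9E)-2-[(2R)-5-hydroxy-1,1-dimethoxypentan-2-yl]-2-(hydroxymethyl)-6,10,14-trimethylpentadeca-5,9,13-trienoate, via ring diol 15 (not isolated), via dialdehyde 16 (not isolated)
Conditions: NaBH4, MeOH, 0 °C; then NaIO4, aq. NaHCO3/THF, rt; then NaBH4, 0 °C
Reagents that add atoms: none
Why: Ketone reduction gives a vicinal diol that periodate cleaves (glycol cleavage), and the second borohydride charge reduces both aldehydes while the hindered methyl ester and the acetal should survive; this opens ring B and releases the hydroxymethyl and 3-hydroxypropyl arms with both stereocentres intact.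

Step 9
Reactants: 17 diol ester
Product: 18 methyl (2R,5E,9E)-2-{[tert-butyl(dimethyl)silyl]oxymethyl}-2-[(2R)-5-{[tert-butyl(dimethyl)silyl]oxy}-1,1-dimethoxypentan-2-yl]-6,10,14-trimethylpentadeca-5,9,13-trienoate
Conditions: TBSCl (2.5 equiv), imidazole, DMF, rt
Reagents that add atoms: tert-butyl(chloro)dimethylsilane, CC(C)(C)[Si](C)(C)Cl
Why: Standard silylation of both primary alcohols, needed because the next steps use Grignard, triflating and oxidising reagents.

Step 10
Reactants: 18 bis-silyl ester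
Product: 19 1-[(1R,4E,8E)-1-{[tert-butyl(dimethyl)silyl]oxymethyl}-1-[(2R)-5-{[tert-butyl(dimethyl)silyl]oxy}-1,1-dimethoxypentan-2-yl]-5,9,13-trimethyltetradeca-4,8,12-trien-1-yl]cyclopropan-1-ol
Conditions: EtMgBr (4 equiv, slow addition), Ti(OiPr)4 (1.0 equiv), THF, 0 °C to rt
Reagents that add atoms: ethylmagnesium bromide, CC[Mg]Br
Why: Kulinkovich reaction: the titanacyclopropane formed from EtMgBr and Ti(OiPr)4 should add twice to the only ester and turn its carbonyl carbon into the carbinol carbon of a 1-substituted cyclopropanol, while silyl ethers, acetal and trisubstituted alkenes are inert.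

Step 11
Reactants: 19 cyclopropanol acetal
Product: 20 (2R)-5-{[tert-butyl(dimethyl)silyl]oxy}-2-[(1R,4E,8E)-1-{[tert-butyl(dimethyl)silyl]oxymethyl}-5,9,13-trimethyl-1-[1-(triethylsilyloxy)cyclopropyl]tetradeca-4,8,12-trien-1-yl]pentanal
Conditions: Et3SiOTf (3 equiv), 2,4,6-collidine (4.5 equiv), CH2Cl2, 0 °C; then H2O, rt
Reagents that add atoms: triethylsilyl trifluoromethanesulfonate, CC[Si](CC)(CC)OS(=O)(=O)C(F)(F)F; water, O
Why: The silyl triflate/collidine pair should silylate the tertiary cyclopropanol and convert the dimethyl acetal, through a pyridinium intermediate, into the aldehyde on aqueous work-up, under non-acidic conditions that spare the TBS ethers and the α-stereocentre.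

Step 12
Reactants: 20 aldehyde, 21 methyl propionate
Product: 22 methyl (4R)-7-{[tert-butyl(dimethyl)silyl]oxy}-4-[(1R,4E,8E)-1-{[tert-butyl(dimethyl)silyl]oxymethyl}-5,9,13-trimethyl-1-[1-(triethylsilyloxy)cyclopropyl]tetradeca-4,8,12-trien-1-yl]-3-hydroxy-2-methylheptanoate
Conditions: LiN(i-Pr)2, 21, THF, −78 °C; then 20, −78 °C; aq. NH4Cl
Reagents that add atoms: none
Why: Aldol addition of the lithium ester enolate to the hindered aldehyde at low temperature, where α-epimerisation should not compete; the two new centres are removed in steps 13 and 14.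

Step 13
Reactants: 22 β-hydroxy ester
Product: 23 methyl (4R)-7-{[tert-butyl(dimethyl)silyl]oxy}-4-[(1R,4E,8E)-1-{[tert-butyl(dimethyl)silyl]oxymethyl}-5,9,13-trimethyl-1-[1-(triethylsilyloxy)cyclopropyl]tetradeca-4,8,12-trien-1-yl]-2-methyl-3-oxoheptanoate
Conditions: Dess–Martin periodinane, NaHCO3, CH2Cl2, 0 °C to rt
Reagents that add atoms: none
Why: Buffered periodinane oxidation of the secondary alcohol should give the α-methyl β-keto ester without epimerising the adjacent stereocentre.

Step 14
Reactants: 23 β-keto ester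
Product: 24 methyl (2E,4R)-7-{[tert-butyl(dimethyl)silyl]oxy}-4-[(1R,4E,8E)-1-{[tert-butyl(dimethyl)silyl]oxymethyl}-5,9,13-trimethyl-1-[1-(triethylsilyloxy)cyclopropyl]tetradeca-4,8,12-trien-1-yl]-2-methyl-3-(trifluoromethylsulfonyloxy)hept-2-enoate
Conditions: Tf2O, aq. Me4NOH, toluene, 0 °C
Reagents that add atoms: trifluoromethanesulfonic anhydride, O=S(=O)(OS(=O)(=O)C(F)(F)F)C(F)(F)F
Why: O-Triflation of the non-chelated tetramethylammonium enolate, which prefers the W-shaped form with the enolate oxygen anti to the ester carbonyl, should give the E enol triflate (triflate cis to the methyl group), the geometry the target alkene needs.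

Step 15
Reactants: 24 E enol triflate with silylated cyclopropanol
Product: 25 methyl (2Z)-2-[(2S,3R)-3-{[tert-butyl(dimethyl)silyl]oxymethyl}-2-(3-{[tert-butyl(dimethyl)silyl]oxy}propyl)-4-oxo-3-[(3E,7E)-4,8,12-trimethyltrideca-3,7,11-trien-1-yl]cyclohexylidene]propanoate
Conditions: Pd2(dba)3 (5 mol%), XPhos (12 mol%), K3PO4 (3 equiv), toluene, 80 °C
Reagents that add atoms: none
Why: Proposed new method: zerovalent palladium inserts into the C–OTf bond with retention of alkene geometry, the resulting cationic alkenylpalladium triflate (divalent palladium) engages the oxygen of the neighbouring 1-siloxycyclopropane, the silyl group passing to triflate and phosphate, and strain-driven β-carbon elimination opens the three-membered ring to a palladium ketone homoenolate with the metal on the future ring A C6. The closest known reaction type is the palladium-catalysed ring-opening cross-coupling of cyclopropanols and siloxycyclopropanes with aryl halides and triflates, including intramolecular arylations; here the electrophile is a β-triflyloxy enoate and the coupling is intramolecular. Ring A closes by C(sp3)–C(sp2) reductive elimination from a seven-membered palladacycle, the alkene ending exocyclic to the new six-membered ring. No stereocentre is created; the two existing centres are not epimerisable under these conditions, and the tetrasubstituted alkene geometry is carried over from 24 because oxidative addition and reductive elimination are both stereoretentive. The step needs reductive elimination to outrun β-hydride elimination of the homoenolate, which the bulky biaryl phosphine and the intramolecular chelated arrangement should secure, and it needs the triflate not to be displaced at carbon by an oxygen nucleophile, which is secured by keeping the cyclopropanol silylated and using a weak insoluble base so that no free alkoxide is present.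

Step 16
Reactants: 25 ring A ketone
Product: 26 methyl (2Z)-2-[(2S,3R,4R)-3-{[tert-butyl(dimethyl)silyl]oxymethyl}-2-(3-{[tert-butyl(dimethyl)silyl]oxy}propyl)-4-hydroxy-4-methyl-3-[(3E,7E)-4,8,12-trimethyltrideca-3,7,11-trien-1-yl]cyclohexylidene]propanoate
Conditions: MeLi, CeCl3 (anhydrous), THF, −78 °C
Reagents that add atoms: methyllithium, [Li]C
Why: Organocerium 1,2-addition to the hindered ketone in the presence of the enoate; allylic 1,3-strain from the Z ester holds the C2 side chain axial and blocks the axial trajectory on that face, and the silylated neighbour cannot chelate, so methyl should enter equatorially and leave the hydroxyl cis to the hydroxymethyl and oxypropyl groups (4R).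

Step 17
Reactants: 26 hydroxy ester
Product: 27 (2Z)-2-[(2S,3R,4R)-3-{[tert-butyl(dimethyl)silyl]oxymethyl}-2-(3-{[tert-butyl(dimethyl)silyl]oxy}propyl)-4-hydroxy-4-methyl-3-[(3E,7E)-4,8,12-trimethyltrideca-3,7,11-trien-1-yl]cyclohexylidene]propan-1-ol
Conditions: i-Bu2AlH (4 equiv), CH2Cl2, −78 to 0 °C; aq. potassium sodium tartrate
Reagents that add atoms: none
Why: Hydride reduction of the tetrasubstituted enoate should stop at the allylic alcohol by 1,2-reduction, with the alkene geometry unchanged.

Step 18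
Reactants: 27 bis-silyl diol
Product: 28 (2Z)-2-[(2S,3R,4R)-4-hydroxy-3-(hydroxymethyl)-2-(3-hydroxypropyl)-4-methyl-3-[(3E,7E)-4,8,12-trimethyltrideca-3,7,11-trien-1-yl]cyclohexylidene]propan-1-ol
Conditions: Bu4NF, THF, rt
Reagents that add atoms: none
Why: Fluoride cleavage of both primary silyl ethers at the alcohol stage, before the base-sensitive enal is present.

Step 19
Reactants: 28 tetraol
Product: 29 CNP0284886.2, (2Z)-2-[(2S,3R,4R)-4-hydroxy-3-(hydroxymethyl)-2-(3-hydroxypropyl)-4-methyl-3-[(3E,7E)-4,8,12-trimethyltrideca-3,7,11-trien-1-yl]cyclohexylidene]propanal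
Conditions: MnO2 (activated), CH2Cl2, rt
Reagents that add atoms: none
Why: MnO2 should oxidise only the allylic primary alcohol, leaving the two saturated primary alcohols and the tertiary alcohol untouched (chemoselective allylic oxidation).

**Compound list**

1 | (2E,6E)-farnesol | CC(C)=CCC/C(C)=C/CC/C(C)=C/CO | starting material
2 | (2E,6E)-farnesal | CC(C)=CCC/C(C)=C/CC/C(C)=C/C=O | intermediate
3 | (3E,7E)-4,8,12-trimethyltrideca-1,3,7,11-tetraene | CC(C)=CCC/C(C)=C/CC/C(C)=C/C=C | intermediate
4 | 9-[(3E,7E)-4,8,12-trimethyltrideca-3,7,11-trien-1-yl]-9-borabicyclo[3.3.1]nonane | CC(C)=CCC/C(C)=C/CC/C(C)=C/CCB1C2CCCC1CCC2 | intermediate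
5 | (3E,7E)-4,8,12-trimethyltrideca-3,7,11-trien-1-ol (homofarnesol) | CC(C)=CCC/C(C)=C/CC/C(C)=C/CCO | intermediate
6 | (3E,7E)-1-iodo-4,8,12-trimethyltrideca-3,7,11-triene (homofarnesyl iodide) | CC(C)=CCC/C(C)=C/CC/C(C)=C/CCI | intermediate
7 | methyl acetoacetate | COC(=O)CC(C)=O | starting material
8 | (E)-4,4-dimethoxybut-2-enal | COC(OC)/C=C/C=O | starting material
9 | methyl (3R)-2-acetyl-3-(dimethoxymethyl)-5-oxopentanoate | COC(=O)C(C(C)=O)[C@@H](CC=O)C(OC)OC | intermediate
10 | methyl (6R)-6-(dimethoxymethyl)-4-hydroxy-2-oxocyclohexane-1-carboxylate | COC(=O)C1C(=O)CC(O)C[C@H]1C(OC)OC | intermediate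
11 | methyl (6R)-6-(dimethoxymethyl)-2-oxocyclohex-3-ene-1-carboxylate | COC(=O)C1C(=O)C=CC[C@H]1C(OC)OC | intermediate
12 | methyl (1R,6R)-6-(dimethoxymethyl)-2-oxo-1-[(3E,7E)-4,8,12-trimethyltrideca-3,7,11-trien-1-yl]cyclohex-3-ene-1-carboxylate | CC(C)=CCC/C(C)=C/CC/C(C)=C/CC[C@]1(C(=O)OC)C(=O)C=CC[C@H]1C(OC)OC | intermediate
13 | lithium enolate of the 3,4-dihydro ketone from 12 (enolate between the ketone carbon and C3) | CC(C)=CCC/C(C)=C/CC/C(C)=C/CC[C@]1(C(=O)OC)C(O[Li])=CCC[C@H]1C(OC)OC | intermediate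
14 | methyl (1R,6R)-6-(dimethoxymethyl)-3-hydroxy-2-oxo-1-[(3E,7E)-4,8,12-trimethyltrideca-3,7,11-trien-1-yl]cyclohexane-1-carboxylate | CC(C)=CCC/C(C)=C/CC/C(C)=C/CC[C@]1(C(=O)OC)C(=O)C(O)CC[C@H]1C(OC)OC | intermediate
15 | methyl (1R,6R)-6-(dimethoxymethyl)-2,3-dihydroxy-1-[(3E,7E)-4,8,12-trimethyltrideca-3,7,11-trien-1-yl]cyclohexane-1-carboxylate | CC(C)=CCC/C(C)=C/CC/C(C)=C/CC[C@]1(C(=O)OC)C(O)C(O)CC[C@H]1C(OC)OC | intermediate
16 | methyl (2R,5E,9E)-2-[(2R)-1,1-dimethoxy-5-oxopentan-2-yl]-2-formyl-6,10,14-trimethylpentadeca-5,9,13-trienoate | CC(C)=CCC/C(C)=C/CC/C(C)=C/CC[C@](C(=O)OC)(C=O)[C@@H](CCC=O)C(OC)OC | intermediate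
17 | methyl (2R,5E,9E)-2-[(2R)-5-hydroxy-1,1-dimethoxypentan-2-yl]-2-(hydroxymethyl)-6,10,14-trimethylpentadeca-5,9,13-trienoate | CC(C)=CCC/C(C)=C/CC/C(C)=C/CC[C@](C(=O)OC)(CO)[C@@H](CCCO)C(OC)OC | intermediate
18 | bis-TBS ether of 17 | CC(C)=CCC/C(C)=C/CC/C(C)=C/CC[C@](C(=O)OC)(CO[Si](C)(C)C(C)(C)C)[C@@H](CCCO[Si](C)(C)C(C)(C)C)C(OC)OC | intermediate
19 | cyclopropanol from 18 (name in step 10) | CC(C)=CCC/C(C)=C/CC/C(C)=C/CC[C@](C1(O)CC1)(CO[Si](C)(C)C(C)(C)C)[C@@H](CCCO[Si](C)(C)C(C)(C)C)C(OC)OC | intermediate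
20 | aldehyde with triethylsilyl-protected cyclopropanol (name in step 11) | CC(C)=CCC/C(C)=C/CC/C(C)=C/CC[C@](C1(O[Si](CC)(CC)CC)CC1)(CO[Si](C)(C)C(C)(C)C)[C@@H](CCCO[Si](C)(C)C(C)(C)C)C=O | intermediate
21 | methyl propionate | CCC(=O)OC | starting material
22 | β-hydroxy ester (name in step 12) | CC(C)=CCC/C(C)=C/CC/C(C)=C/CC[C@](C1(O[Si](CC)(CC)CC)CC1)(CO[Si](C)(C)C(C)(C)C)[C@@H](CCCO[Si](C)(C)C(C)(C)C)C(O)C(C)C(=O)OC | intermediate
23 | α-methyl β-keto ester (name in step 13) | CC(C)=CCC/C(C)=C/CC/C(C)=C/CC[C@](C1(O[Si](CC)(CC)CC)CC1)(CO[Si](C)(C)C(C)(C)C)[C@@H](CCCO[Si](C)(C)C(C)(C)C)C(=O)C(C)C(=O)OC | intermediate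
24 | (2E,4R) enol triflate (name in step 14) | CC(C)=CCC/C(C)=C/CC/C(C)=C/CC[C@](C1(O[Si](CC)(CC)CC)CC1)(CO[Si](C)(C)C(C)(C)C)[C@@H](CCCO[Si](C)(C)C(C)(C)C)/C(OS(=O)(=O)C(F)(F)F)=C(/C)C(=O)OC | intermediate
25 | ring A ketone, (2Z), (2S,3R) (name in step 15) | CC(C)=CCC/C(C)=C/CC/C(C)=C/CC[C@]1(CO[Si](C)(C)C(C)(C)C)[C@@H](CCCO[Si](C)(C)C(C)(C)C)/C(=C(/C)C(=O)OC)CCC1=O | intermediate
26 | tertiary alcohol ester, (2Z), (2S,3R,4R) (name in step 16) | CC(C)=CCC/C(C)=C/CC/C(C)=C/CC[C@]1(CO[Si](C)(C)C(C)(C)C)[C@@H](CCCO[Si](C)(C)C(C)(C)C)/C(=C(/C)C(=O)OC)CC[C@@]1(C)O | intermediate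
27 | allylic alcohol, bis-TBS (name in step 17) | CC(C)=CCC/C(C)=C/CC/C(C)=C/CC[C@]1(CO[Si](C)(C)C(C)(C)C)[C@@H](CCCO[Si](C)(C)C(C)(C)C)/C(=C(/C)CO)CC[C@@]1(C)O | intermediate
28 | tetraol (name in step 18) | CC(C)=CCC/C(C)=C/CC/C(C)=C/CC[C@]1(CO)[C@@H](CCCO)/C(=C(/C)CO)CC[C@@]1(C)O | intermediate
29 | CNP0284886.2 (name in step 19) | CC(C)=CCC/C(C)=C/CC/C(C)=C/CC[C@]1(CO)[C@@H](CCCO)/C(=C(/C)C=O)CC[C@@]1(C)O | target

**Counts**

Total step count: 19. Longest linear sequence: 18 steps (1 to 6 in steps 1–4, then steps 6–19 to 29); the branch from 7 and 8 is 15 steps.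

**Steps most likely to fail, with fallbacks**

1. Step 15 (Proposed new method). The risk is that the silylated cyclopropanol does not hand its carbon to palladium, or that β-hydride elimination of the homoenolate and reduction of the alkenyl palladium species win over ring closure. The fallback uses an intramolecular B-alkyl Suzuki–Miyaura coupling, sets out from 18 and returns at 25. Ester 18 is reduced with i-Bu2AlH at −78 °C to the neopentyl aldehyde F1, and vinylmagnesium bromide gives the allylic alcohol F2 (both epimers serve). Et3SiOTf/2,4,6-collidine and then water silylate the carbinol and unmask the aldehyde F3. Aldol addition with 21 gives the β-hydroxy ester F4, periodinane oxidation the β-keto ester F5 and Tf2O/aq. Me4NOH the E enol triflate F6, as in steps 12 to 14. 9-BBN hydroborates the terminal vinyl group to the alkylborane F7, which PdCl2(dppf), AsPh3 and Cs2CO3 in DMF/THF/water close to the ring A silyl ether F8. Pyridinium p-toluenesulfonate in MeOH at 0 °C removes only the triethylsilyl group to give the secondary alcohol F9, and periodinane oxidation gives ketone 25.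

2. Step 10. The risk is that the titanacyclopropane does not add to the ester, which sits on a fully substituted carbon flanked by a silyloxymethyl group. The fallback builds the protected cyclopropanol from a methyl ketone, sets out from 18 and returns at 20. Me3SiCH2Li adds once to ester 18 to give the α-silyl ketone F10, and methanol work-up gives the methyl ketone F11. LiN(i-Pr)2 and Et3SiCl give the only possible silyl enol ether F12. Simmons–Smith cyclopropanation with Et2Zn and CH2I2, which is faster on the electron-rich enol ether than on the trisubstituted alkenes, gives the cyclopropyl silyl ether F13. Et3SiOTf/2,4,6-collidine and then water cleave the acetal to give 20.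

3. Step 16. The risk is poor facial selectivity of the methyl addition, because the axial homofarnesyl group next to the carbonyl hinders the equatorial path while the axial C2 side chain hinders the axial one. The fallback sets C4 by a hydroxyl-directed epoxidation, sets out from 25 and returns at 28. Methylenation of 25 with Zn, CH2Br2 and TiCl4 gives the exocyclic alkene F14, and Bu4NF gives the diol F15. VO(acac)2 and t-BuOOH, directed by the hydroxymethyl group on the neighbouring quaternary carbon, deliver oxygen to the face of that group and give the spiro-epoxide F16. LiAlH4 opens the epoxide at its CH2 terminus and reduces the ester in the same operation to give tetraol 28.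

**Further compounds**

F1 | step 15 | aldehyde from 18 (ester carbon as CHO) | CC(C)=CCC/C(C)=C/CC/C(C)=C/CC[C@](C=O)(CO[Si](C)(C)C(C)(C)C)[C@@H](CCCO[Si](C)(C)C(C)(C)C)C(OC)OC
F2 | step 15 | allylic alcohol from F1 and vinylmagnesium bromide | CC(C)=CCC/C(C)=C/CC/C(C)=C/CC[C@](C(O)C=C)(CO[Si](C)(C)C(C)(C)C)[C@@H](CCCO[Si](C)(C)C(C)(C)C)C(OC)OC
F3 | step 15 | aldehyde with triethylsilyl-protected allylic alcohol | CC(C)=CCC/C(C)=C/CC/C(C)=C/CC[C@](C(O[Si](CC)(CC)CC)C=C)(CO[Si](C)(C)C(C)(C)C)[C@@H](CCCO[Si](C)(C)C(C)(C)C)C=O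
F4 | step 15 | β-hydroxy ester from F3 and 21 | CC(C)=CCC/C(C)=C/CC/C(C)=C/CC[C@](C(O[Si](CC)(CC)CC)C=C)(CO[Si](C)(C)C(C)(C)C)[C@@H](CCCO[Si](C)(C)C(C)(C)C)C(O)C(C)C(=O)OC
F5 | step 15 | α-methyl β-keto ester from F4 | CC(C)=CCC/C(C)=C/CC/C(C)=C/CC[C@](C(O[Si](CC)(CC)CC)C=C)(CO[Si](C)(C)C(C)(C)C)[C@@H](CCCO[Si](C)(C)C(C)(C)C)C(=O)C(C)C(=O)OC
F6 | step 15 | E enol triflate from F5 | CC(C)=CCC/C(C)=C/CC/C(C)=C/CC[C@](C(O[Si](CC)(CC)CC)C=C)(CO[Si](C)(C)C(C)(C)C)[C@@H](CCCO[Si](C)(C)C(C)(C)C)/C(OS(=O)(=O)C(F)(F)F)=C(/C)C(=O)OC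
F7 | step 15 | B-alkyl-9-BBN from F6 | CC(C)=CCC/C(C)=C/CC/C(C)=C/CC[C@](C(O[Si](CC)(CC)CC)CCB1C2CCCC1CCC2)(CO[Si](C)(C)C(C)(C)C)[C@@H](CCCO[Si](C)(C)C(C)(C)C)/C(OS(=O)(=O)C(F)(F)F)=C(/C)C(=O)OC
F8 | step 15 | ring A triethylsilyl ether (C4 carbinol protected) | CC(C)=CCC/C(C)=C/CC/C(C)=C/CC[C@]1(CO[Si](C)(C)C(C)(C)C)[C@@H](CCCO[Si](C)(C)C(C)(C)C)/C(=C(/C)C(=O)OC)CCC1O[Si](CC)(CC)CC
F9 | step 15 | ring A secondary alcohol at C4 | CC(C)=CCC/C(C)=C/CC/C(C)=C/CC[C@]1(CO[Si](C)(C)C(C)(C)C)[C@@H](CCCO[Si](C)(C)C(C)(C)C)/C(=C(/C)C(=O)OC)CCC1O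
F10 | step 10 | α-(trimethylsilyl)methyl ketone from 18 | CC(C)=CCC/C(C)=C/CC/C(C)=C/CC[C@](C(=O)C[Si](C)(C)C)(CO[Si](C)(C)C(C)(C)C)[C@@H](CCCO[Si](C)(C)C(C)(C)C)C(OC)OC
F11 | step 10 | methyl ketone | CC(C)=CCC/C(C)=C/CC/C(C)=C/CC[C@](C(C)=O)(CO[Si](C)(C)C(C)(C)C)[C@@H](CCCO[Si](C)(C)C(C)(C)C)C(OC)OC
F12 | step 10 | triethylsilyl enol ether of F11 | CC(C)=CCC/C(C)=C/CC/C(C)=C/CC[C@](C(=C)O[Si](CC)(CC)CC)(CO[Si](C)(C)C(C)(C)C)[C@@H](CCCO[Si](C)(C)C(C)(C)C)C(OC)OC
F13 | step 10 | cyclopropyl triethylsilyl ether with dimethyl acetal | CC(C)=CCC/C(C)=C/CC/C(C)=C/CC[C@](C1(O[Si](CC)(CC)CC)CC1)(CO[Si](C)(C)C(C)(C)C)[C@@H](CCCO[Si](C)(C)C(C)(C)C)C(OC)OC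
F14 | step 16 | exocyclic methylene compound from 25 | CC(C)=CCC/C(C)=C/CC/C(C)=C/CC[C@]1(CO[Si](C)(C)C(C)(C)C)[C@@H](CCCO[Si](C)(C)C(C)(C)C)/C(=C(/C)C(=O)OC)CCC1=C
F15 | step 16 | diol from F14 | CC(C)=CCC/C(C)=C/CC/C(C)=C/CC[C@]1(CO)[C@@H](CCCO)/C(=C(/C)C(=O)OC)CCC1=C
F16 | step 16 | spiro-epoxide, oxygen syn to the hydroxymethyl group | CC(C)=CCC/C(C)=C/CC/C(C)=C/CC[C@]1(CO)[C@@H](CCCO)/C(=C(/C)C(=O)OC)CC[C@@]12OC2
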